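The readings were computed for substances that don't exist; noise was put on by code.

The ratio of incoming ligand to starting complex charged runs from 0.227 at noon to 2.27 at dawn, and we ask what that does to the complex with one exchanged.

| flask | starting complex | incoming ligand | leaving ligand | remark | time |
|---|---|---|---|---|---|
| elm | 0.88 M | 0.25 M | 0.88 M | run made earlier |  |
| oak | 0.88 M | 3 M | 0.88 M | run made earlier |  |
| noon | 0.88 M | 0.200 M | 0.880 M |  | 2.0 min |
| midnight | 0.88 M | 0.400 M | 0.880 M |  | 2.0 min |
| autumn | 0.88 M | 0.800 M | 0.880 M |  | 2.0 min |
| dawn | 0.88 M | 2.00 M | 0.880 M |  | 2.0 min |

- elm (time / s: complex with one exchanged / %, starting complex / %): 10.0: 4.8, 93.3; 15.0: 7.7, 93.1; 30.0: 10.9, 85.8; 50.0: 14.0, 82.5; 60.0: 14.7, 80.4; 80.0: 15.6, 78.6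
- oak (time / s: complex with one exchanged / %, starting complex / %): 10.0: 29.7, 48.0; 15.0: 29.7, 34.9; 30.0: 22.0, 17.3; 50.0: 13.2, 8.1; 60.0: 9.7, 5.6; 80.0: 7.6, 4.1

(scatter of a reading: 0.5 percentage points)

- "hardly changes" means that all values lie within two and a half points (for a concentration: within two and a half percent of the largest)

- amount of complex with one exchanged at the end, in percent of the starting complex charged for noon, midnight, autumn, dawn, in this order
- how that number moves from the first to the last of them (rises all the way / rises, then falls / hardly changes / falls all the way / falls, then rises)

In the oak run the complex with one exchanged reads 29.7% at both 10.0 s and 15.0 s, so it is then made about as fast as it is used. If both steps take incoming ligand, the starting complex over that complex, 1.40 in these readings, is the ratio of the second rate constant to the first. The two are alike. So the ligand takes the two forms with like rate constants. The concentration that sets its rate is then the sum of the forms that still take it, near 0.88 M as long as the complex stays in those forms, and the ligand decays pseudo-first-order.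

We need a constant. In oak the starting complex falls to 48.0% by 10.0 s, which at the charged ligand gives 0.0245 M⁻¹ s⁻¹. But the ligand did not stay at its charge. Counting the complex in neither form as exchanged twice, we reckon 0.654 M taken up in oak. The mean ligand then gives 0.0275 M⁻¹ s⁻¹.

So we carry 0.478 min, the ligand half-life: the time in which the complex, at its charge, halves the free incoming ligand. As long as the complex keeps taking ligand at its charge, it doesn't change with the ligand charge. After 2.0 min we reckon the fraction left at 5.50%.

Is this sound? Take elm, which played no part in it. The ligand landed per complex, 0.243, leaves 78.4% of the starting complex at 80.0 s, and elm reads 78.6%.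

The same rule leaves 80.7% at noon, 42.4% at autumn and 11.7% at dawn. Dawn is the shakiest, with more ligand than complex. Now we read the complex with one exchanged off the runs at those shares. Elm gives 14.7% at 80.4%, which suits noon. Oak gives 29.7% near autumn's share, and between 22.0% and 13.2% near dawn's. But oak got there in seconds, and autumn has 2.0 min. Elm at 80.0 s has lost 21.4% of the starting complex and shows 15.6% of the complex with one exchanged, so a longer stay may cost that complex something, and we take autumn lower. We expect a rise, then a fall.

The forecast gave 12%, 18%, 21% and 15%, rises, then falls, noting that “In elm the incoming ligand is nearly used up”. The flask gives 12.9%, 20.1%, 24.8% and 13.7%: rises, then falls.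

    starting complex + incoming ligand → leaving ligand + complex with one exchanged (k = 0.0273 M⁻¹ s⁻¹)
    complex with two exchanged + incoming ligand → leaving ligand + complex with three exchanged (k = 0.0332 M⁻¹ s⁻¹)
    complex with one exchanged ⇌ isomer of the product (K = 0.280, k = 0.00468 s⁻¹)
    leaving ligand + complex with one exchanged → side product (k = 8.41 × 10⁻⁴ M⁻¹ s⁻¹)
    complex with one exchanged + incoming ligand → leaving ligand + complex with two exchanged (k = 0.0358 M⁻¹ s⁻¹)

At noon the half-life of the incoming ligand by the first step alone, 0.59 min at the end, is shorter than the time 2.0 min, and our 0.478 min left 5.50% where the flask holds 5.4%. At midnight, with twice the noon charge, the same half-life gives the same fraction, and 5.3% of the ligand stands. At dawn, with 46.2% of the complex at the end in the form with three exchanged, 11% of the ligand stands.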